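## Analysis of the target

The target (24) is a B-type proanthocyanidin dimer: an upper (−)-epicatechin 3-O-gallate unit (rings A, C, B; atoms C2, C3, C4) is bonded through C4 to C8 of ring D of a lower (−)-epigallocatechin 3-O-gallate unit (rings D, F, E; atoms C2', C3', C4'). It has five stereocentres, all R. C2/C3 are cis on ring C, C2'/C3' are cis on ring F, and the ring D substituent at C4 is trans to the C3 oxygen and therefore trans to ring B. Fourteen free phenols (one catechol, three pyrogallols) make it sensitive to air and base; the two gallate esters can migrate or hydrolyse; acid can cleave the C4–C8 bond through a ring A-stabilised C4 cation. The customary assembly, capture of a C4 cation by a second flavan, has to fight oligomerisation and C6/C8 regiochemistry, and it does nothing for the less stable 2,3-cis arrangement, which is needed twice. Rings A and D are almost identical phloroglucinol ethers, so the configuration at C4 rests on a remote difference. The feature used here is that rings C and F share one pattern: the phenolic oxygen (O1 on C8a of ring A, O1' on C8a of ring D) and the C3 (C3') oxygen stand as in an anti addition across a (Z)-C2=C3 (C2'=C3') bond. That is what a cis-epoxide gives when the neighbouring phenol opens it at the benzylic carbon with inversion, so two cis-styrenes (ring B–C2=C3 and ring E–C2'=C3') encode four of the five stereocentres and only C4 must be set beforehand.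

## Retrosynthetic reasoning

**24 ⇒ 23.** Fifteen O–benzyl bonds are cut. Carrying every phenol as a benzyl ether allows one neutral hydrogenolysis at the end, which leaves the esters and the C4–C8 bond alone. The forward step must remove all fifteen without reducing the cyclic benzylic ethers at C2 and C2'.

**23 ⇒ 21 + 22.** The two ester C–O bonds at O3 and O3' are cut. Late esterification keeps the gallates away from fluoride, acid and oxidant, and diol 21 has no other free hydroxyl. The forward step must acylate the axial C3–OH beside the C4 aryl group.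

**21 ⇒ 19 (through 20).** O1–C2 and O1'–C2' are cut. These carbons are benzylic, so the ring A and ring D phenols can open the oxiranes in the 6-endo sense. Inversion at C2 (C2') with C3–O (C3'–O) untouched turns each cis-epoxide into a 2,3-cis-flavan-3-ol. The forward step must stay SN2-like, without ionisation and without 5-exo closure.

**19 ⇒ 18 (key disconnection).** The four C–O bonds of the two oxiranes are cut. Both alkenes of 18 are (Z)-aryl–CH=CH–sp3 units, so one chiral (salen)manganese catalyst can treat them alike. C4 is the only stereocentre of 18 and four are gained. The forward step needs enantioface selection at both sites, preserved cis geometry, and no attack on the arenes.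

**18 ⇒ 17 ⇒ 16.** Each (Z)-alkene comes from an alkyne by syn semihydrogenation, which fixes the geometry. The two phenols that later become O1 and O1' are masked as silyl ethers, since free phloroglucinol-type phenols would not survive the oxidation and would open the epoxides prematurely.

**16 ⇒ 13 + 14 (through 15).** The C4–C4a bond to ring A is cut. Ring A then arrives as the symmetric phenol 14, which can be used in excess to suppress over-alkylation. Ring D of 13 has no free ortho position, so the electrophile cannot easily condense with itself. The ortho-quinone methide 15 is the natural reactivity of such a carbinol, and the two phenolic hydroxyls give a bifunctional chiral phosphoric acid two points of contact. The forward step must attack ortho (not para) on 14 and on one face of 15.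

**13 ⇒ 10 + 12.** The C3–C4 bond is cut: an acetylide adds to an aldehyde. The carbinol configuration is irrelevant because it is lost in 15.

**10 ⇒ 8.** The bond between C8 of ring D and the formyl carbon (the later C4) is cut. The phenol directs formylation to its only free ortho carbon.

**8 ⇒ 6 ⇒ 2 + 5.** The lower arm C4'–C3'≡C2'–ring E comes from acetylide addition to aldehyde 2 followed by reductive removal of the carbinol oxygen through ortho-quinone methide 7. This avoids a regiochemically ambiguous C-propargylation of a phloroglucinol; the formyl carbon of 2 becomes C4'.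

**5 ⇒ 4 ⇒ 3; 12 ⇒ 11; 2 ⇒ 1.** Terminal alkynes come from aldehydes by one-carbon homologation; benzyl ethers by alkylation, with the chelated hydroxyl of 1 left free.

## Alternatives that were turned down

**Alternative 1:** The disconnection is the aryl ether bond O1–C8a of ring C. In the precursor A2, C4 carries two identical 2-fluoro-4,6-bis(benzyloxy)phenyl groups and is not yet stereogenic; C2 and C3 are in place, with O3 as an allyl ether. In the forward key step a strong amide base forms the C2 alkoxide of A2, which displaces fluoride from one of the two diastereotopic fluoroarenes. This closes ring C, turns that arene into ring A, leaves the other as a latent ring D and fixes C4, giving A1.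
- For it: C4 is set by group selection in a six-membered transition state under the influence of C2 and C3. No enantioselective construction of a methine between two look-alike rings is needed, the C2–O bond is never broken, and no benzylic epoxide is handled. On these points it is stronger than the chosen route.
- Against it: the fluoroarene is a poor SNAr substrate. The carbons that would carry the negative charge of the Meisenheimer intermediate are ortho and para to the two benzyloxy donors, so forcing conditions would be needed, under which a benzylic alkoxide with a β-allyloxy group can eliminate or fragment. The 3,4-trans outcome rests only on conformational preference.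
- A1 is also far from the target. The remaining C–F bond must become C8a–O1', ring D lacks the C4a carbon from which ring F, C2' and C3' would be built in a separate stereocontrolled sequence, and the allyl ether must be exchanged for the gallate.
- Comparison: the chosen strategy spends one enantioselective Friedel–Crafts step on C4 and then makes both pyran rings and four stereocentres from 18 in two operations.

**Alternative 2:** The disconnection is the C4a–C8a bond of ring A, which is built last from an open triketide chain. In the forward key step methoxide converts the 3,5-dioxo ester A4 into A3 by attack of the C4a methylene on the ester carbonyl and tautomerisation of the cyclohexanetrione to the phloroglucinol.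
- For it: C4 is bonded to an sp3 chain when it is made, so there is no C6/C8 question, no quinone methide, no oligomerisation, and no electron-rich ring A has to survive an oxidation. In this it is cleaner than the chosen route.
- Against it: A4 must already contain the whole lower unit and three contiguous stereocentres (C2, C3, C4) with differentiated silyl ethers, a long linear exercise in acyclic stereocontrol. The carbon that must act as nucleophile (C4a) is the least acidic and most hindered α-position, while the doubly activated methylenes favour closure of an enol oxygen onto the ester to a 4-hydroxy-2-pyrone. A3 then has three free phenols on ring A that must be told apart for closure of ring C and for protection.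
- Comparison: the chosen route takes rings A and D from 1 and 14, needs no aromatisation and sets the stereocentres by catalyst control. It gives up the regiochemical certainty of this alternative and offers instead an electrophile (13) whose ring D has no free ortho position.

**Alternative 3:** The disconnection is C3–C4 and O1–C2 of ring C. In the forward key step a chiral BINOL-derived phosphoric acid dehydrates the diaryl carbinol A6 (ring A phenol plus the complete, silyl-protected lower unit) to the ring A ortho-quinone methide. The enol of the α-galloyloxy ketone A7 adds to C4, and the phenol closes on the ketone carbon to give the 2-hydroxyflavan 3-gallate A5 as C2 anomers.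
- For it: it is the most convergent plan. Ring B, C2, C3 and the upper gallate arrive in one step, the lower unit could come from the natural flavan-3-ol pool, and no electron-rich intermediate is oxidised. In step count it would beat the chosen route.
- Against it: A7 is a weakly enolisable monoketone, the methide carbon derived from A6 carries a doubly ortho-substituted aryl group, and the acid must control C3 and C4 against the bias of the lower unit.
- The C2 hemiketal of A5 must then be reduced through a ring B-stabilised oxocarbenium ion. Hydride delivery cis to H3 is opposed by the C4 aryl group on that face. Ring-opening of A5 to the β-aryl ketone also invites acyl migration and elimination.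
- Comparison: the chosen strategy uses a phosphoric acid only for the single centre C4, with a slim alkynyl group as second substituent, and takes the 2,3-cis relation of both units from alkene geometry instead of from a hydride reduction. It pays for this with more steps.

Key step: step 12

**Remarks on the chemistry (assumptions).**
- Flavan numbering is used throughout: unprimed atoms for the upper unit, primed atoms for the lower unit, ring D carbons named as C8, C8a, C4a of ring D.
- The (S,S)-manganese catalyst is assigned by analogy with cis-β-methylstyrene, for which this enantiomer gives the (1S,2R)-oxide, the same spatial sense as (2S,3R) and (2'S,3'R) here. If a model study shows the opposite sense, the (R,R)-catalyst is used.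
- The phosphoric acid is taken as whichever enantiomer delivers the (R)-configuration at C4. Its sense of induction cannot be derived with certainty for this substrate.
- Compounds 11, 14 and 22 are taken as commercially available.

## Route

Step 1
Reactants: 1 2,4,6-trihydroxybenzaldehyde
Product: 2 2,4-bis(benzyloxy)-6-hydroxybenzaldehyde
Conditions: BnBr (2.05 equiv), K2CO3 (2.2 equiv), DMF, 0 °C → rt
Reagents that add atoms: benzyl bromide, BrCc1ccccc1
Why: Williamson etherification; the hydroxyl hydrogen-bonded to the formyl group is the least nucleophilic, so two equivalents of benzyl bromide should stop at the 2,4-diether, and any triether is removed by chromatography.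

Step 2
Reactants: 3 3,4,5-trihydroxybenzaldehyde
Product: 4 3,4,5-tris(benzyloxy)benzaldehyde
Conditions: BnBr (3.5 equiv), K2CO3 (4 equiv), DMF, 60 °C, under N2
Reagents that add atoms: benzyl bromide, BrCc1ccccc1
Why: Exhaustive Williamson benzylation of the three phenols; exclusion of air protects the pyrogallol until it is alkylated.

Step 3
Reactants: 4 3,4,5-tris(benzyloxy)benzaldehyde
Product: 5 1,2,3-tris(benzyloxy)-5-ethynylbenzene
Conditions: dimethyl (1-diazo-2-oxopropyl)phosphonate (1.3 equiv), K2CO3 (2 equiv), MeOH/THF, rt
Reagents that add atoms: dimethyl (1-diazo-2-oxopropyl)phosphonate, COP(=O)(OC)C(=[N+]=[N-])C(C)=O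
Why: Ohira–Bestmann homologation; methanolysis of the acetyl group frees the diazomethylphosphonate anion, which olefinates the aldehyde, and the diazoalkene loses N2 and rearranges to the terminal alkyne.

Step 4
Reactants: 2 2,4-bis(benzyloxy)-6-hydroxybenzaldehyde; 5 1,2,3-tris(benzyloxy)-5-ethynylbenzene
Product: 6 rac-1-[2,4-bis(benzyloxy)-6-hydroxyphenyl]-3-[3,4,5-tris(benzyloxy)phenyl]prop-2-yn-1-ol
Conditions: 5 (2.3 equiv), n-BuLi (2.2 equiv), THF, −78 °C; then 2, −78 → 0 °C; aq. NH4Cl
Reagents that add atoms: none
Why: Addition of a lithium acetylide to an aldehyde; the first equivalent deprotonates the phenol, the excess alkyne is recovered, and the carbinol configuration is irrelevant because it is removed in step 5.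

Step 5
Reactants: 6 rac-1-[2,4-bis(benzyloxy)-6-hydroxyphenyl]-3-[3,4,5-tris(benzyloxy)phenyl]prop-2-yn-1-ol
Product: 8 3,5-bis(benzyloxy)-2-{3-[3,4,5-tris(benzyloxy)phenyl]prop-2-yn-1-yl}phenol, via ortho-quinone methide 7 (not isolated)
Conditions: diethyl 2,6-dimethyl-1,4-dihydropyridine-3,5-dicarboxylate (Hantzsch ester, 1.5 equiv), (PhO)2P(O)OH (10 mol%), CH2Cl2, 0 °C → rt
Reagents that add atoms: none
Why: Brønsted acid-catalysed dehydration to the ortho-quinone methide and transfer hydrogenation at its exocyclic carbon, the known ionic reduction of ortho-hydroxybenzylic alcohols; the Hantzsch ester is a far better hydride donor than any arene present is a carbon nucleophile, so reduction should outrun self-condensation.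

Step 6
Reactants: 8 3,5-bis(benzyloxy)-2-{3-[3,4,5-tris(benzyloxy)phenyl]prop-2-yn-1-yl}phenol
Product: 10 4,6-bis(benzyloxy)-2-hydroxy-3-{3-[3,4,5-tris(benzyloxy)phenyl]prop-2-yn-1-yl}benzaldehyde, via hydroxymethyl phenol 9 (not isolated)
Conditions: MgCl2 (3 equiv), Et3N (6 equiv), (CH2O)n (10 equiv), THF, 65 °C; dilute HCl work-up
Reagents that add atoms: paraformaldehyde (as formaldehyde), C=O
Why: Casnati–Skattebøl ortho-formylation; the magnesium phenoxide delivers formaldehyde through a chelate to its only free ortho carbon, and the benzylic alkoxide then passes hydride to a second formaldehyde, so the para position between the two benzyloxy groups is not touched.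

Step 7
Reactants: 11 3,4-bis(benzyloxy)benzaldehyde
Product: 12 1,2-bis(benzyloxy)-4-ethynylbenzene
Conditions: dimethyl (1-diazo-2-oxopropyl)phosphonate (1.3 equiv), K2CO3 (2 equiv), MeOH/THF, rt
Reagents that add atoms: dimethyl (1-diazo-2-oxopropyl)phosphonate, COP(=O)(OC)C(=[N+]=[N-])C(C)=O
Why: Ohira–Bestmann homologation, as in step 3.

Step 8
Reactants: 10 4,6-bis(benzyloxy)-2-hydroxy-3-{3-[3,4,5-tris(benzyloxy)phenyl]prop-2-yn-1-yl}benzaldehyde; 12 1,2-bis(benzyloxy)-4-ethynylbenzene
Product: 13 rac-1-[4,6-bis(benzyloxy)-2-hydroxy-3-{3-[3,4,5-tris(benzyloxy)phenyl]prop-2-yn-1-yl}phenyl]-3-[3,4-bis(benzyloxy)phenyl]prop-2-yn-1-ol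
Conditions: 12 (2.3 equiv), n-BuLi (2.2 equiv), THF, −78 °C; then 10, −78 → 0 °C; aq. NH4Cl
Reagents that add atoms: none
Why: Acetylide addition to the aldehyde as in step 4; the acetylide is not basic enough to deprotonate the diarylpropyne methylene of the phenoxide, and the new carbinol centre is erased in step 9.

Step 9
Reactants: 13 rac-1-[4,6-bis(benzyloxy)-2-hydroxy-3-{3-[3,4,5-tris(benzyloxy)phenyl]prop-2-yn-1-yl}phenyl]-3-[3,4-bis(benzyloxy)phenyl]prop-2-yn-1-ol; 14 3,5-bis(benzyloxy)phenol
Product: 16 (3R)-1-[3,4-bis(benzyloxy)phenyl]-3-[2,4-bis(benzyloxy)-6-hydroxyphenyl]-3-[4,6-bis(benzyloxy)-2-hydroxy-3-{3-[3,4,5-tris(benzyloxy)phenyl]prop-2-yn-1-yl}phenyl]prop-1-yne, via ortho-quinone methide 15 (not isolated)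
Conditions: 13 added over 4 h to 14 (4 equiv) and 3,3'-bis(2,4,6-triisopropylphenyl)-1,1'-binaphthyl-2,2'-diyl hydrogen phosphate (10 mol%, enantiomer that gives the required C4 configuration), 5 Å molecular sieves, CH2Cl2, −40 °C
Reagents that add atoms: none
Why: Chiral phosphoric acid-catalysed Friedel–Crafts alkylation through an ortho-quinone methide, a known reaction of ortho-hydroxybenzylic and propargylic alcohols with electron-rich arenes. The acid holds the carbonyl oxygen of 15 and the hydroxyl of 14, delivering the ortho carbon of 14 to one face of the exocyclic carbon and so setting C4 (R). Excess 14 and slow addition of 13 keep the product from being alkylated again.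

Step 10
Reactants: 16 (3R)-bis-alkyne diphenol
Product: 17 bis(tert-butyldimethylsilyl) ether of 16 (both phenols silylated, C4 R)
Conditions: tert-butyldimethylsilyl triflate (3 equiv), 2,6-lutidine (5 equiv), CH2Cl2, 0 °C → rt
Reagents that add atoms: tert-butyldimethylsilyl trifluoromethanesulfonate, CC(C)(C)[Si](C)(C)OS(=O)(=O)C(F)(F)F
Why: Silylation of two hindered phenols with the reactive silyl triflate and a hindered base; the mask keeps the phenols out of the oxidation in step 12, and C4 is not affected.

Step 11
Reactants: 17 bis-alkyne bis(silyl ether)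
Product: 18 (1Z,3R)-1-[3,4-bis(benzyloxy)phenyl]-3-[2,4-bis(benzyloxy)-6-(tert-butyldimethylsilyloxy)phenyl]-3-[4,6-bis(benzyloxy)-2-(tert-butyldimethylsilyloxy)-3-{(2Z)-3-[3,4,5-tris(benzyloxy)phenyl]prop-2-en-1-yl}phenyl]prop-1-ene
Conditions: H2 (1 atm), Pd/CaCO3 poisoned with Pb(OAc)2 (Lindlar catalyst), quinoline, EtOAc, rt, stopped after uptake of 2 equiv
Reagents that add atoms: none
Why: Lindlar semihydrogenation; syn delivery of hydrogen on the poisoned palladium surface gives both (Z)-alkenes, quinoline suppresses over-reduction and double-bond migration towards C4, and benzyl ethers are not cleaved on this catalyst.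

Step 12
Reactants: 18 bis-(Z)-alkene
Product: 19 bis-cis-epoxide with (2S,3R) configuration at the upper oxirane, (2'S,3'R) at the lower oxirane and C4 R; rings A and D as silyl ethers
Conditions: chloro[(S,S)-N,N'-bis(3,5-di-tert-butylsalicylidene)-1,2-cyclohexanediaminato]manganese (10 mol%), N-methylmorpholine N-oxide (10 equiv), mCPBA (4 equiv, in portions), CH2Cl2, −78 °C; cold aq. NaOH/Na2S2O3 quench; chromatography on Et3N-deactivated silica
Reagents that add atoms: 3-chloroperoxybenzoic acid, OOC(=O)c1cccc(Cl)c1
Why: Jacobsen–Katsuki epoxidation of cis-β-substituted styrenes, run at two sites of one molecule. The peracid, moderated as its N-oxide salt, oxidises the trivalent manganese complex to a pentavalent oxomanganese species with the N-oxide as axial ligand, and each alkene approaches it side-on over the diamine bridge with its aryl group turned away from the tert-butyl groups. Each oxirane is closed by oxygen-atom transfer in two stages: the oxygen first bonds to the non-benzylic carbon (C3, C3'), and the benzylic radical at C2 (C2') then collapses onto the same oxygen. C2, C3, C2' and C3' are set by the (S,S)-diamine backbone, which selects the same enantioface at both alkenes because both present the aryl–CH=CH–sp3 pattern; the cis relation within each oxirane comes from the (Z)-geometry of 18. The step needs enantioface selection at two sites, retention of cis geometry, and chemoselectivity for the alkenes over rings A and D and the C4–H bond. Conjugation with a donor-substituted aryl ring makes each alkene the most reactive site towards the electrophilic oxo species; −78 °C and the axial N-oxide favour radical collapse over C2–C3 rotation; the silyl ethers keep the phenols out; and the peracid protocol avoids NaOCl, which would chlorinate the trialkoxyarenes. The remote C4 centre should exert only a small bias that the catalyst overrides, and a mismatch would appear as a separable diastereomer.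

Step 13
Reactants: 19 bis-cis-epoxide
Product: 21 nona-O-benzyl dimer diol with (2R,3R,4R) and (2'R,3'R) configuration (upper unit benzylated at O5, O7 and both ring B oxygens; lower unit at O5, O7 of ring D and the three ring E oxygens; free hydroxyls at C3 and C3'), via diphenol bis-epoxide 20 (not isolated)
Conditions: n-Bu4NF/AcOH (1:1, 3 equiv), THF, 0 °C; pH 7 buffer wash; then pyridinium p-toluenesulfonate (0.2 equiv), CH2Cl2, −20 → 0 °C
Reagents that add atoms: none
Why: Buffered fluoride removes the aryl silyl ethers without leaving free phenoxide, which could close in the 5-exo mode. Mild acid then lets each phenol open its epoxide at the benzylic carbon in a 6-endo process with inversion at C2 and C2' while C3–O and C3'–O stay intact (intramolecular epoxide opening by a phenol, known for flavan-3-ols), turning each cis-epoxide into a 2,3-cis-flavan-3-ol.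

Step 14
Reactants: 21 nona-O-benzyl dimer diol; 22 3,4,5-tris(benzyloxy)benzoic acid
Product: 23 pentadeca-O-benzyl digallate (3-O- and 3'-O-[3,4,5-tris(benzyloxy)benzoyl] esters of 21)
Conditions: 22 (3 equiv), DCC (3.3 equiv), DMAP (1 equiv), CH2Cl2, rt
Reagents that add atoms: none
Why: Steglich esterification of the only two free hydroxyls; the acylpyridinium formed with DMAP is reactive enough for the axial C3–OH, and no stereocentre is touched.

Step 15
Reactants: 23 pentadeca-O-benzyl digallate
Product: 24 (−)-epicatechin 3-O-gallate-(4β→8)-(−)-epigallocatechin 3-O-gallate (target)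
Conditions: H2 (1 atm), Pd(OH)2/C, THF/MeOH/H2O, rt; filtration under argon, purification on Sephadex LH-20
Reagents that add atoms: none
Why: Hydrogenolysis of fifteen benzyl ethers under neutral conditions; aryl esters, the C4–C8 bond and the cyclic benzylic ethers at C2 and C2' are known to persist under these conditions in catechin gallate chemistry.

## Compound list

1 | 2,4,6-trihydroxybenzaldehyde | O=Cc1c(O)cc(O)cc1O | starting material
2 | 2,4-bis(benzyloxy)-6-hydroxybenzaldehyde | O=Cc1c(O)cc(OCc9ccccc9)cc1OCc9ccccc9 | intermediate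
3 | 3,4,5-trihydroxybenzaldehyde | O=Cc1cc(O)c(O)c(O)c1 | starting material
4 | 3,4,5-tris(benzyloxy)benzaldehyde | O=Cc1cc(OCc9ccccc9)c(OCc9ccccc9)c(OCc9ccccc9)c1 | intermediate
5 | 1,2,3-tris(benzyloxy)-5-ethynylbenzene | C#Cc1cc(OCc9ccccc9)c(OCc9ccccc9)c(OCc9ccccc9)c1 | intermediate
6 | rac-1-[2,4-bis(benzyloxy)-6-hydroxyphenyl]-3-[3,4,5-tris(benzyloxy)phenyl]prop-2-yn-1-ol | OC(C#Cc1cc(OCc9ccccc9)c(OCc9ccccc9)c(OCc9ccccc9)c1)c2c(O)cc(OCc9ccccc9)cc2OCc9ccccc9 | intermediate
7 | 3,5-bis(benzyloxy)-6-{3-[3,4,5-tris(benzyloxy)phenyl]prop-2-yn-1-ylidene}cyclohexa-2,4-dien-1-one (ortho-quinone methide, not isolated) | O=C1C=C(OCc9ccccc9)C=C(OCc9ccccc9)C1=CC#Cc2cc(OCc9ccccc9)c(OCc9ccccc9)c(OCc9ccccc9)c2 | intermediate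
8 | 3,5-bis(benzyloxy)-2-{3-[3,4,5-tris(benzyloxy)phenyl]prop-2-yn-1-yl}phenol | Oc1cc(OCc9ccccc9)cc(OCc9ccccc9)c1CC#Cc2cc(OCc9ccccc9)c(OCc9ccccc9)c(OCc9ccccc9)c2 | intermediate
9 | 3,5-bis(benzyloxy)-2-(hydroxymethyl)-6-{3-[3,4,5-tris(benzyloxy)phenyl]prop-2-yn-1-yl}phenol (as magnesium salt, not isolated) | OCc1c(O)c(CC#Cc2cc(OCc9ccccc9)c(OCc9ccccc9)c(OCc9ccccc9)c2)c(OCc9ccccc9)cc1OCc9ccccc9 | intermediate
10 | 4,6-bis(benzyloxy)-2-hydroxy-3-{3-[3,4,5-tris(benzyloxy)phenyl]prop-2-yn-1-yl}benzaldehyde | O=Cc1c(O)c(CC#Cc2cc(OCc9ccccc9)c(OCc9ccccc9)c(OCc9ccccc9)c2)c(OCc9ccccc9)cc1OCc9ccccc9 | intermediate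
11 | 3,4-bis(benzyloxy)benzaldehyde | O=Cc1ccc(OCc9ccccc9)c(OCc9ccccc9)c1 | starting material
12 | 1,2-bis(benzyloxy)-4-ethynylbenzene | C#Cc1ccc(OCc9ccccc9)c(OCc9ccccc9)c1 | intermediate
13 | rac-1-[4,6-bis(benzyloxy)-2-hydroxy-3-{3-[3,4,5-tris(benzyloxy)phenyl]prop-2-yn-1-yl}phenyl]-3-[3,4-bis(benzyloxy)phenyl]prop-2-yn-1-ol | OC(C#Cc1ccc(OCc9ccccc9)c(OCc9ccccc9)c1)c2c(O)c(CC#Cc3cc(OCc9ccccc9)c(OCc9ccccc9)c(OCc9ccccc9)c3)c(OCc9ccccc9)cc2OCc9ccccc9 | intermediate
14 | 3,5-bis(benzyloxy)phenol | Oc1cc(OCc9ccccc9)cc(OCc9ccccc9)c1 | starting material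
15 | 3,5-bis(benzyloxy)-6-{3-[3,4-bis(benzyloxy)phenyl]prop-2-yn-1-ylidene}-2-{3-[3,4,5-tris(benzyloxy)phenyl]prop-2-yn-1-yl}cyclohexa-2,4-dien-1-one (ortho-quinone methide, not isolated) | O=C1C(CC#Cc3cc(OCc9ccccc9)c(OCc9ccccc9)c(OCc9ccccc9)c3)=C(OCc9ccccc9)C=C(OCc9ccccc9)C1=CC#Cc2ccc(OCc9ccccc9)c(OCc9ccccc9)c2 | intermediate
16 | (3R)-1-[3,4-bis(benzyloxy)phenyl]-3-[2,4-bis(benzyloxy)-6-hydroxyphenyl]-3-[4,6-bis(benzyloxy)-2-hydroxy-3-{3-[3,4,5-tris(benzyloxy)phenyl]prop-2-yn-1-yl}phenyl]prop-1-yne | c9ccccc9COc1ccc(C#C[C@@H](c3c(OCc9ccccc9)cc(OCc9ccccc9)c(CC#Cc6cc(OCc9ccccc9)c(OCc9ccccc9)c(OCc9ccccc9)c6)c3O)c4c(OCc9ccccc9)cc(OCc9ccccc9)cc4O)cc1OCc9ccccc9 | intermediate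
17 | bis(tert-butyldimethylsilyl) ether of 16, C4 (R) | c9ccccc9COc1ccc(C#C[C@@H](c3c(OCc9ccccc9)cc(OCc9ccccc9)c(CC#Cc6cc(OCc9ccccc9)c(OCc9ccccc9)c(OCc9ccccc9)c6)c3O[Si](C)(C)C(C)(C)C)c4c(OCc9ccccc9)cc(OCc9ccccc9)cc4O[Si](C)(C)C(C)(C)C)cc1OCc9ccccc9 | intermediate
18 | bis-(Z)-alkene, C4 (R), rings A and D as silyl ethers | c9ccccc9COc1ccc(/C=C\[C@@H](c3c(OCc9ccccc9)cc(OCc9ccccc9)c(C/C=C\c6cc(OCc9ccccc9)c(OCc9ccccc9)c(OCc9ccccc9)c6)c3O[Si](C)(C)C(C)(C)C)c4c(OCc9ccccc9)cc(OCc9ccccc9)cc4O[Si](C)(C)C(C)(C)C)cc1OCc9ccccc9 | intermediate
19 | bis-cis-epoxide, (2S,3R,4R) and (2'S,3'R), rings A and D as silyl ethers | c9ccccc9COc1ccc([C@@H]2O[C@@H]2[C@@H](c3c(OCc9ccccc9)cc(OCc9ccccc9)c(C[C@H]5O[C@H]5c6cc(OCc9ccccc9)c(OCc9ccccc9)c(OCc9ccccc9)c6)c3O[Si](C)(C)C(C)(C)C)c4c(OCc9ccccc9)cc(OCc9ccccc9)cc4O[Si](C)(C)C(C)(C)C)cc1OCc9ccccc9 | intermediate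
20 | diphenol bis-cis-epoxide, (2S,3R,4R) and (2'S,3'R) (not isolated) | c9ccccc9COc1ccc([C@@H]2O[C@@H]2[C@@H](c3c(OCc9ccccc9)cc(OCc9ccccc9)c(C[C@H]5O[C@H]5c6cc(OCc9ccccc9)c(OCc9ccccc9)c(OCc9ccccc9)c6)c3O)c4c(OCc9ccccc9)cc(OCc9ccccc9)cc4O)cc1OCc9ccccc9 | intermediate
21 | nona-O-benzyl dimer diol, (2R,3R,4R) and (2'R,3'R), free hydroxyls at C3 and C3' | O[C@@H]1[C@@H](c2c(OCc9ccccc9)cc(OCc9ccccc9)c3c2O[C@H](c4cc(OCc9ccccc9)c(OCc9ccccc9)c(OCc9ccccc9)c4)[C@H](O)C3)c5c(OCc9ccccc9)cc(OCc9ccccc9)cc5O[C@@H]1c6ccc(OCc9ccccc9)c(OCc9ccccc9)c6 | intermediate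
22 | 3,4,5-tris(benzyloxy)benzoic acid | OC(=O)c1cc(OCc9ccccc9)c(OCc9ccccc9)c(OCc9ccccc9)c1 | starting material
23 | pentadeca-O-benzyl digallate, (2R,3R,4R) and (2'R,3'R) | O=C(O[C@@H]1[C@@H](c2c(OCc9ccccc9)cc(OCc9ccccc9)c3c2O[C@H](c4cc(OCc9ccccc9)c(OCc9ccccc9)c(OCc9ccccc9)c4)[C@H](OC(=O)c7cc(OCc9ccccc9)c(OCc9ccccc9)c(OCc9ccccc9)c7)C3)c5c(OCc9ccccc9)cc(OCc9ccccc9)cc5O[C@@H]1c6ccc(OCc9ccccc9)c(OCc9ccccc9)c6)c8cc(OCc9ccccc9)c(OCc9ccccc9)c(OCc9ccccc9)c8 | intermediate
24 | (−)-epicatechin 3-O-gallate-(4β→8)-(−)-epigallocatechin 3-O-gallate | O=C(O[C@@H]1[C@@H](c2c(O)cc(O)c3c2O[C@H](c2cc(O)c(O)c(O)c2)[C@H](OC(=O)c2cc(O)c(O)c(O)c2)C3)c2c(O)cc(O)cc2O[C@@H]1c1ccc(O)c(O)c1)c1cc(O)c(O)c(O)c1 | target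

## Step count and risk

Total: 15 steps. Longest linear sequence: 13 steps (3 → 4 → 5 → 6 → 8 → 10 → 13 → 16 → 17 → 18 → 19 → 21 → 23 → 24; steps 2, 3, 4, 5, 6, 8, 9, 10, 11, 12, 13, 14, 15).

**Step 12 (key step).**
- What may go wrong: leakage from cis to trans epoxide, because the donor-substituted rings B and E stabilise the benzylic radical and give it time to rotate before it closes. Facial selectivity may also be weak at the upper alkene, whose allylic carbon C4 carries two bulky aryl groups that can disturb the side-on approach. Some oxidation of the electron-rich arenes is possible.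
- Fallback: epoxidation with a chiral dioxirane (Shi epoxidation). A glucose-derived spiro ketone bearing an N-aryl oxazolidinone, the catalyst class made for cis-alkenes, is used in the enantiomeric form that gives the (2S,3R) sense, with KHSO5 (as 2KHSO5·KHSO4·K2SO4) and K2CO3 in MeCN/dimethoxymethane/water at 0 °C. Oxygen is transferred from the dioxirane in one concerted step through a spiro transition state, so no intermediate exists that could lose the alkene geometry, and no metal-oxo species or hypochlorite is present. It sets out from 18 and returns at 19 and makes no compound outside the list (F0).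

**Step 9.**
- What may go wrong: low facial discrimination on 15, whose exocyclic carbon is flanked by two ring substituents and whose exocyclic double bond can exist as two geometric isomers; attack at the para carbon of 14; a second alkylation of 16 at its free ring A position.
- Fallback: resolution instead of asymmetric catalysis. The coupling is run with achiral (PhO)2P(O)OH under the same excess of 14, and the racemate is separated by preparative chromatography on a chiral stationary phase. The (S)-enantiomer of 16 F1 is set aside. It sets out from 13 and 14 and returns at 16.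

**Step 13.**
- What may go wrong: ionisation of the C2–O bond of the ring B epoxide (para-benzyloxy donor) before the phenol arrives. A rotated cation gives the C2 epimer, or a hydride shift gives a benzyl ketone (Meinwald rearrangement). 5-exo closure at C3' is a second danger.
- Fallback: a stepwise, acid-free closure that moves the inversion to a Mitsunobu reaction.
  - 19 is treated with CO2 (1 atm) and n-Bu4NI with a phenolic hydrogen-bond donor at 45 °C. Double inversion at the benzylic carbon gives the cis-fused bis(cyclic carbonate) F2 with retention at all four carbons.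
  - K2CO3 in MeOH/THF cleaves the carbonates to the erythro,erythro-tetraol bis(silyl ether) F3.
  - n-Bu4NF/AcOH gives the tetraol diphenol F4.
  - PPh3 and diisopropyl azodicarboxylate in THF at 0 °C close both pyran rings by displacement of the benzylic hydroxyls by the phenols with inversion (the known Mitsunobu cyclisation of 1-aryl-3-(2-hydroxyaryl)propane-1,2-diols to flavan-3-ols).
  - It sets out from 19 and returns at 21.

**Step 11.**
- What may go wrong: over-reduction of the fast lower alkyne while the hindered upper alkyne lags; palladium hydride-mediated Z→E isomerisation; migration of the upper double bond into conjugation with rings A and D, which would erase C4.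
- Fallback: stoichiometric cis-reduction without hydrogen. Ti(OiPr)4 with two equivalents of i-PrMgCl (divalent titanium) in Et2O at −50 °C forms a titanium–alkyne complex at each triple bond, and protonolysis with water gives the (Z)-alkenes. Over-reduction and hydride-mediated isomerisation are excluded. It sets out from 17 and returns at 18 and makes no compound outside the list (F0).

**Step 6.**
- What may go wrong: isomerisation of the 1,3-diarylpropyne unit of 8 to the conjugated allene under warm amine and phenoxide; slow hydroxymethylation at an ortho carbon flanked by two substituents.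
- Fallback: exchange the roles of the partners in the Friedel–Crafts step so that no formylation is needed. The lithium acetylide of 12 is added to 2 to give rac-1-[2,4-bis(benzyloxy)-6-hydroxyphenyl]-3-[3,4-bis(benzyloxy)phenyl]prop-2-yn-1-ol F5. Under the chiral phosphoric acid of step 9 (enantiomer chosen for the (R)-product), the quinone methide of this ring A carbinol is captured by the free ortho carbon of 8 (3 equiv, recovered), forming the C4–C8 bond to ring D. It sets out from 8 (with 2 and 12) and returns at 16, bypassing 10 and 13. Its price is that the ring A carbinol can condense with itself, which the excess of 8 has to suppress.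

## Further compounds

F1 | step 9 | (3S)-enantiomer of bis-alkyne diphenol 16 | c9ccccc9COc1ccc(C#C[C@H](c3c(OCc9ccccc9)cc(OCc9ccccc9)c(CC#Cc6cc(OCc9ccccc9)c(OCc9ccccc9)c(OCc9ccccc9)c6)c3O)c4c(OCc9ccccc9)cc(OCc9ccccc9)cc4O)cc1OCc9ccccc9
F2 | step 13 | bis(cyclic carbonate) from 19: both oxiranes replaced with retention by cis-1,3-dioxolan-2-ones, rings A and D as silyl ethers | c9ccccc9COc1ccc([C@@H]2OC(=O)O[C@@H]2[C@@H](c3c(OCc9ccccc9)cc(OCc9ccccc9)c(C[C@H]5OC(=O)O[C@H]5c6cc(OCc9ccccc9)c(OCc9ccccc9)c(OCc9ccccc9)c6)c3O[Si](C)(C)C(C)(C)C)c4c(OCc9ccccc9)cc(OCc9ccccc9)cc4O[Si](C)(C)C(C)(C)C)cc1OCc9ccccc9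
F3 | step 13 | erythro,erythro-tetraol with (2S,3R,4R) and (2'S,3'R) configuration, rings A and D as silyl ethers | c9ccccc9COc1ccc([C@H](O)[C@H](O)[C@@H](c3c(OCc9ccccc9)cc(OCc9ccccc9)c(C[C@@H](O)[C@@H](O)c6cc(OCc9ccccc9)c(OCc9ccccc9)c(OCc9ccccc9)c6)c3O[Si](C)(C)C(C)(C)C)c4c(OCc9ccccc9)cc(OCc9ccccc9)cc4O[Si](C)(C)C(C)(C)C)cc1OCc9ccccc9
F4 | step 13 | erythro,erythro-tetraol diphenol with (2S,3R,4R) and (2'S,3'R) configuration | c9ccccc9COc1ccc([C@H](O)[C@H](O)[C@@H](c3c(OCc9ccccc9)cc(OCc9ccccc9)c(C[C@@H](O)[C@@H](O)c6cc(OCc9ccccc9)c(OCc9ccccc9)c(OCc9ccccc9)c6)c3O)c4c(OCc9ccccc9)cc(OCc9ccccc9)cc4O)cc1OCc9ccccc9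
F5 | step 6 | rac-1-[2,4-bis(benzyloxy)-6-hydroxyphenyl]-3-[3,4-bis(benzyloxy)phenyl]prop-2-yn-1-ol | OC(C#Cc1ccc(OCc9ccccc9)c(OCc9ccccc9)c1)c2c(O)cc(OCc9ccccc9)cc2OCc9ccccc9
F0 | step 12 | none | none
F0 | step 11 | none | none
A1 | alternative 1 | (2R,3R,4R)-3-(allyloxy)-5,7-bis(benzyloxy)-2-[3,4-bis(benzyloxy)phenyl]-4-[2,4-bis(benzyloxy)-6-fluorophenyl]chromane | C=CCO[C@@H]1[C@@H](c2c(OCc9ccccc9)cc(OCc9ccccc9)cc2F)c4c(OCc9ccccc9)cc(OCc9ccccc9)cc4O[C@@H]1c5ccc(OCc9ccccc9)c(OCc9ccccc9)c5
A2 | alternative 1 | (1R,2R)-2-(allyloxy)-1-[3,4-bis(benzyloxy)phenyl]-3,3-bis[2,4-bis(benzyloxy)-6-fluorophenyl]propan-1-ol | C=CCO[C@@H]([C@H](O)c5ccc(OCc9ccccc9)c(OCc9ccccc9)c5)C(c2c(OCc9ccccc9)cc(OCc9ccccc9)cc2F)c4c(OCc9ccccc9)cc(OCc9ccccc9)cc4F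
A3 | alternative 2 | 2-substituted benzene-1,3,5-triol (ring A) with open ring C: C4 bears the protected lower unit through C8 of ring D, C3 a tert-butyldimethylsilyl ether, C2 a triethylsilyl ether and ring B | Oc4cc(O)c([C@H](c2c(OCc9ccccc9)cc(OCc9ccccc9)c3c2O[C@H](c6cc(OCc9ccccc9)c(OCc9ccccc9)c(OCc9ccccc9)c6)[C@H](O[Si](C)(C)C(C)(C)C)C3)[C@@H](O[Si](C)(C)C(C)(C)C)[C@@H](O[Si](CC)(CC)CC)c5ccc(OCc9ccccc9)c(OCc9ccccc9)c5)c(O)c4
A4 | alternative 2 | methyl 9-[3,4-bis(benzyloxy)phenyl]-8-(tert-butyldimethylsilyloxy)-3,5-dioxo-9-(triethylsilyloxy)nonanoate carrying the protected lower unit at C7 (configuration as in A3) | COC(=O)CC(=O)CC(=O)C[C@H](c2c(OCc9ccccc9)cc(OCc9ccccc9)c3c2O[C@H](c6cc(OCc9ccccc9)c(OCc9ccccc9)c(OCc9ccccc9)c6)[C@H](O[Si](C)(C)C(C)(C)C)C3)[C@@H](O[Si](C)(C)C(C)(C)C)[C@@H](O[Si](CC)(CC)CC)c5ccc(OCc9ccccc9)c(OCc9ccccc9)c5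
A5 | alternative 3 | 2-hydroxyflavan 3-[3,4,5-tris(benzyloxy)benzoate] hemiketal with the protected lower unit at C4 (C2 anomers) | O=C(O[C@@H]1[C@@H](c2c(OCc9ccccc9)cc(OCc9ccccc9)c3c2O[C@H](c6cc(OCc9ccccc9)c(OCc9ccccc9)c(OCc9ccccc9)c6)[C@H](O[Si](C)(C)C(C)(C)C)C3)c4c(OCc9ccccc9)cc(OCc9ccccc9)cc4OC1(O)c5ccc(OCc9ccccc9)c(OCc9ccccc9)c5)c7cc(OCc9ccccc9)c(OCc9ccccc9)c(OCc9ccccc9)c7
A6 | alternative 3 | [2,4-bis(benzyloxy)-6-hydroxyphenyl](protected lower flavan-8-yl)methanol (carbinol epimers) | OC(c4c(OCc9ccccc9)cc(OCc9ccccc9)cc4O)c2c(OCc9ccccc9)cc(OCc9ccccc9)c3c2O[C@H](c6cc(OCc9ccccc9)c(OCc9ccccc9)c(OCc9ccccc9)c6)[C@H](O[Si](C)(C)C(C)(C)C)C3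
A7 | alternative 3 | 2-[3,4-bis(benzyloxy)phenyl]-2-oxoethyl 3,4,5-tris(benzyloxy)benzoate | O=C(COC(=O)c7cc(OCc9ccccc9)c(OCc9ccccc9)c(OCc9ccccc9)c7)c5ccc(OCc9ccccc9)c(OCc9ccccc9)c5
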